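(The earlier runs and the new flask were computed from invented constants, noise included.)

The amounts are not what you have to choose: delta, epsilon, gamma and beta each take substrate at 0.066 M and reagent at 0.198 M. The next run is therefore a choice of temperature for 80 min, and that choice hangs on how much of the charge can end as target.

| flask | substrate | reagent | temperature | remark | time |
|---|---|---|---|---|---|
| violet | 0.044 M | 0.198 M | −12 °C | run made earlier |  |
| ochre | 0.099 M | 0.198 M | 37 °C | run made earlier |  |
| blue | 0.066 M | 0.30 M | −12 °C | run made earlier |  |
| delta | 0.066 M | 0.198 M | −5 °C |  | 80 min |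
| epsilon | 0.066 M | 0.198 M | 55 °C |  | 80 min |
| gamma | 0.066 M | 0.198 M | 25 °C |  | 80 min |
| beta | 0.066 M | 0.198 M | −35 °C |  | 80 min |

| run | time / min | target / % | substrate / % |
|---|---|---|---|
| violet | 15.0 | 0 | 65.2 |
| violet | 30.0 | 0.9 | 45.3 |
| violet | 50.0 | 4.5 | 27.8 |
| violet | 60.0 | 3.7 | 22.0 |
| violet | 80.0 | 7.2 | 14.8 |
| ochre | 0.833 | 18.1 | 58.4 |
| ochre | 1.50 | 36.1 | 42.4 |
| ochre | 3.00 | 59.1 | 24.2 |
| ochre | 5.00 | 74.9 | 15.3 |
| ochre | 10.0 | 84.5 | 4.2 |
| blue | 15.0 | 3.4 | 52.1 |
| blue | 30.0 | 1.5 | 30.7 |
| blue | 50.0 | 2.5 | 14.7 |
| blue | 60.0 | 5.1 | 10.0 |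
| blue | 80.0 | 8.2 | 5.7 |

(scatter of a reading: 1 percentage point)



- the best flask by amount of target, in percent of the substrate charged; "all alike" if 1.5 percentage points covers them all (delta / epsilon / gamma / beta / all alike)
- amount of target at the end, in percent of the substrate charged, delta
- amount of target at the end, in percent of the substrate charged, epsilon
- amount of target at the end, in percent of the substrate charged, gamma
- amount of target at the end, in percent of the substrate charged, beta

Read the ochre run as a balance. At 10.0 min ochre shows target 84.5% and substrate 4.2%, so 11.3% of the charge stands in neither column. Divide target by that unseen share and call the result the hold ratio: 7.48 as read at that last point. At 3.00 min the same ratio reads 3.54, and at 5.00 min it reads 7.64. So target gains on the unseen share at first; the last two readings, each with a scatter of 1 percentage point, cannot tell a further rise from a level. Target decaying into that share would pull the ratio down, and these two readings show no fall beyond that scatter.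

I therefore take the ratio, read at 37 °C, as an estimate and not as a bound: if what leaves substrate divides in this proportion, target reaches about 88.2% of the charge. Ochre read target 84.5% at 10.0 min with substrate 4.2% still there, and gamma, at 25 °C, is colder but has 8.00 times that long. Violet, at −12 °C, shows target 7.2% after 80.0 min, which speaks against beta and delta. I would charge gamma and expect about 88.2% from epsilon as well.

The forecast also names gamma, with delta 23%, epsilon 55%, gamma 82% and beta 0.1%. Of ochre's shortfall it says: “That suggests a loss, either a side branch or target decay, probably worse when hot.” My reckoning parts from it on epsilon, 88.2% against 55%.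

The flasks give delta 22.5%, epsilon 87.3%, gamma 90.9% and beta 0.0253%; the best is gamma.

    intermediate ⇌ target (K = 10.0, k = 0.00540 s⁻¹, Ea = 94.0 kJ mol⁻¹, ΔH = −10.0 kJ mol⁻¹)
    2 reagent → self-condensation product (k = 0.00200 L mol⁻¹ s⁻¹, Ea = 77.0 kJ mol⁻¹)
    substrate + reagent → intermediate (k = 0.0320 L mol⁻¹ s⁻¹, Ea = 45.0 kJ mol⁻¹)
    (constants at 25 °C)

In gamma, intermediate and target relax towards each other with a half-life of 1.94 min, short against the run of 80 min. At 80.0 min gamma holds target 90.9% and intermediate 9.09%, a hold ratio of 10.0 against the 7.48 read from ochre; the ratio is here the equilibrium constant of that pair. Epsilon at 80.0 min holds target 87.3% and intermediate 12.6%, a hold ratio of 6.93, and the estimate of 88.2% lies 2.7 points below gamma's target and 0.90 points above epsilon's.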